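**Retrosynthetic overview**
- The last C–C bond is cut between C3 of the chroman-4-one (the only stereocentre) and C6 of the 5-methoxy-2,2-dimethyl-2H-chromene. This gives a racemic 3-bromo-5,7-bis(silyloxy)chroman-4-one and a chromen-6-ylzinc iodide, joined by a nickel-catalysed stereoconvergent Negishi arylation.
- Enabling feature: C3 of the pyranone ring lies directly beside the C4 carbonyl. A C3–Br bond therefore makes this normally nucleophilic α-carbon an electrophile, and it gives a planar, carbonyl-stabilised C3 radical in which the configuration of either bromide enantiomer is erased. The partner, chromene C6 (ortho to OMe, para to the ring oxygen), is the natural nucleophilic site and carries the zinc.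
- Ring order, chromanone half: the pyranone ring is closed first on phloroglucinol (Friedel–Crafts acylation, then O-alkylation), followed by silylation and α-bromination.
- Ring order, chromene half: the 2H-pyran ring is closed on 2,4-dihydroxybenzaldehyde by chelation-controlled chromenylation with prenal; the formyl group then becomes CO2H and is exchanged for iodine at C6.
- The two silyl ethers are removed last under buffered fluoride.

Key step: step 9

Remark: C3 of the target is read as R (C4 > C2 > aryl > H). The sense of induction of the nickel/pybox catalyst cannot be predicted with certainty for this cyclic substrate, so the ligand antipode that delivers the 3R product is to be fixed by a trial coupling; both antipodes are available.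

**Step 1**
Reactants: 1 phloroglucinol; 2 3-chloropropanoic acid
Product: 3 3-chloro-1-(2,4,6-trihydroxyphenyl)propan-1-one
Conditions: CF3SO3H, 80 °C
Reagents that add atoms: none
Why: Friedel–Crafts acylation of the threefold-symmetric, highly nucleophilic arene by the acylium species formed in neat triflic acid; the first acyl group deactivates the ring against a second acylation.

**Step 2**
Reactants: 3 3-chloro-1-(2,4,6-trihydroxyphenyl)propan-1-one
Product: 4 5,7-dihydroxychroman-4-one
Conditions: 2 M NaOH aq, 0 °C to rt; then HCl to pH 3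
Reagents that add atoms: none
Why: Intramolecular Williamson-type O-alkylation by the ortho-phenoxide (6-exo-tet, or elimination to the aryl vinyl ketone and oxa-Michael closure) forms the pyranone ring; the two ortho hydroxyls are equivalent, so there is no regiochemical issue.

**Step 3**
Reactants: 4 5,7-dihydroxychroman-4-one
Product: 5 5,7-bis(tert-butyldimethylsilyloxy)chroman-4-one
Conditions: TBSOTf, 2,6-lutidine, CH2Cl2, 0 °C
Reagents that add atoms: tert-butyldimethylsilyl trifluoromethanesulfonate, CC(C)(C)[Si](C)(C)OS(=O)(=O)C(F)(F)F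
Why: Phenol silylation with a silyl triflate and a hindered pyridine base should also cap the hydrogen-bonded 5-OH without enolising the ketone; silyl ethers are chosen because they tolerate the organozinc and come off at the end without acid or strong base.

**Step 4**
Reactants: 5 5,7-bis(tert-butyldimethylsilyloxy)chroman-4-one
Product: 7 rac-3-bromo-5,7-bis(tert-butyldimethylsilyloxy)chroman-4-one, via trimethylsilyl enol ether 6 (not isolated)
Conditions: TMSOTf, Et3N, CH2Cl2, 0 °C; then NBS, THF, −78 °C
Reagents that add atoms: N-bromosuccinimide, O=C1CCC(=O)N1Br; trimethylsilyl trifluoromethanesulfonate, C[Si](C)(C)OS(=O)(=O)C(F)(F)F (held only in intermediate 6)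
Why: Soft enolisation gives the silyl enol ether, whose C3 is far more nucleophilic than the electron-rich benzene ring, so NBS should brominate only α to the ketone (α-halogenation of a silyl enol ether); the bromide is racemic by design.

**Step 5**
Reactants: 8 2,4-dihydroxybenzaldehyde; 9 3-methylbut-2-enal
Product: 10 5-hydroxy-2,2-dimethyl-2H-chromene-6-carbaldehyde
Conditions: pyridine, 140 °C (sealed tube)
Reagents that add atoms: none
Why: Base-mediated chromenylation (condensation at the carbon between the two oxygens, ortho-quinone methide, oxa-6π electrocyclisation); the 2-OH is locked in a hydrogen bond to the formyl group, so the free 4-OH closes the pyran ring and the angular 5-hydroxy-6-formyl isomer should result.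

**Step 6**
Reactants: 10 5-hydroxy-2,2-dimethyl-2H-chromene-6-carbaldehyde
Product: 11 5-methoxy-2,2-dimethyl-2H-chromene-6-carbaldehyde
Conditions: MeI, K2CO3, DMF, rt
Reagents that add atoms: methyl iodide, CI
Why: Williamson O-methylation of the only acidic site, the chelated phenol.

**Step 7**
Reactants: 11 5-methoxy-2,2-dimethyl-2H-chromene-6-carbaldehyde
Product: 12 5-methoxy-2,2-dimethyl-2H-chromene-6-carboxylic acid
Conditions: NaClO2, NaH2PO4, 2-methylbut-2-ene, t-BuOH/H2O, rt
Reagents that add atoms: sodium chlorite, [Na+].[O-]Cl=O
Why: Pinnick oxidation touches only the aldehyde, and the scavenger alkene consumes the hypochlorous acid that would otherwise attack the chromene double bond or the electron-rich ring.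

**Step 8**
Reactants: 12 5-methoxy-2,2-dimethyl-2H-chromene-6-carboxylic acid
Product: 13 6-iodo-5-methoxy-2,2-dimethyl-2H-chromene
Conditions: I2, K3PO4, MeCN, 100 °C (sealed)
Reagents that add atoms: iodine, II
Why: Ipso-iododecarboxylation of an electron-rich ortho-alkoxybenzoic acid: the aroyl hypoiodite formed from carboxylate and iodine collapses by concerted ipso-iodination with loss of CO2, favoured by the ortho-methoxy and para-alkoxy groups, and places iodine on C6 only.

**Step 9**
Reactants: 13 6-iodo-5-methoxy-2,2-dimethyl-2H-chromene; 7 rac-3-bromo-5,7-bis(tert-butyldimethylsilyloxy)chroman-4-one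
Product: 15 (3R)-5,7-bis(tert-butyldimethylsilyloxy)-3-(5-methoxy-2,2-dimethyl-2H-chromen-6-yl)chroman-4-one, via arylzinc iodide 14 (not isolated)
Conditions: (i) 13 (1.5 equiv), Zn dust (activated with 1,2-dibromoethane/TMSCl), LiCl, THF, 40 °C; (ii) 7, NiCl2·glyme (10 mol %), 2,6-bis[(4R,5S)-4,5-diphenyl-4,5-dihydrooxazol-2-yl]pyridine or its antipode (13 mol %), glyme/THF, −30 °C
Reagents that add atoms: zinc, [Zn] (held only in intermediate 14)
Why: Proposed new method: a Ni(I)–pybox species abstracts bromine from either enantiomer of 7 to give the same planar C3 radical, stabilised by the C4 carbonyl of the pyranone ring; this radical is captured by the chiral aryl–Ni(II) complex formed by transmetalation from 14, and reductive elimination from Ni(III) forges the bond between C3 and chromene C6. The closest known reaction type is the nickel/pybox-catalysed stereoconvergent Negishi α-arylation of racemic acyclic α-bromo ketones with arylzinc halides, extended here to a ring α-bromo ketone with a β-aryloxy group and to an ortho-alkoxy arylzinc. No ring is closed; the only new stereocentre, C3, is set under catalyst control, the ligand distinguishing the faces of the radical through the difference between its C4 carbonyl/peri-silyloxy side and its C2 methylene side. The step needs enantioface selectivity, secured by the choice of ligand antipode, and chemoselectivity for cross-coupling over loss of HBr to the chromone or β-aryloxy elimination, which the weakly basic zinc reagent and −30 °C should secure. The same mildness should keep the enolisable tertiary α-aryl ketone centre of 15 from epimerising once formed. The zinc reagent 14 comes from direct insertion of LiCl-activated zinc into the C6–I bond of 13, which the chromene double bond and the methyl ether tolerate.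

**Step 10**
Reactants: 15 (3R)-5,7-bis(tert-butyldimethylsilyloxy)-3-(5-methoxy-2,2-dimethyl-2H-chromen-6-yl)chroman-4-one
Product: 16 (3R)-5,7-dihydroxy-3-(5-methoxy-2,2-dimethyl-2H-chromen-6-yl)chroman-4-one
Conditions: TBAF, AcOH, THF, 0 °C
Reagents that add atoms: none
Why: Fluoride-mediated cleavage of the two aryl silyl ethers; acetic acid protonates the phenoxides as they form and keeps the medium near neutral, so the enolisable C3 centre and the acid-sensitive chromene are expected to survive.

**Compound list**
1 | phloroglucinol | Oc1cc(O)cc(O)c1 | starting material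
2 | 3-chloropropanoic acid | OC(=O)CCCl | starting material
3 | 3-chloro-1-(2,4,6-trihydroxyphenyl)propan-1-one | O=C(CCCl)c1c(O)cc(O)cc1O | intermediate
4 | 5,7-dihydroxychroman-4-one | O=C1CCOc2cc(O)cc(O)c12 | intermediate
5 | 5,7-bis(tert-butyldimethylsilyloxy)chroman-4-one | O=C1CCOc2cc(O[Si](C)(C)C(C)(C)C)cc(O[Si](C)(C)C(C)(C)C)c12 | intermediate
6 | 5,7-bis(tert-butyldimethylsilyloxy)-4-(trimethylsilyloxy)-2H-chromene | C[Si](C)(C)OC1=CCOc2cc(O[Si](C)(C)C(C)(C)C)cc(O[Si](C)(C)C(C)(C)C)c12 | intermediate
7 | rac-3-bromo-5,7-bis(tert-butyldimethylsilyloxy)chroman-4-one | O=C1C(Br)COc2cc(O[Si](C)(C)C(C)(C)C)cc(O[Si](C)(C)C(C)(C)C)c12 | intermediate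
8 | 2,4-dihydroxybenzaldehyde | O=Cc1ccc(O)cc1O | starting material
9 | 3-methylbut-2-enal | CC(C)=CC=O | starting material
10 | 5-hydroxy-2,2-dimethyl-2H-chromene-6-carbaldehyde | CC1(C)C=Cc2c(O)c(C=O)ccc2O1 | intermediate
11 | 5-methoxy-2,2-dimethyl-2H-chromene-6-carbaldehyde | COc1c(C=O)ccc2OC(C)(C)C=Cc12 | intermediate
12 | 5-methoxy-2,2-dimethyl-2H-chromene-6-carboxylic acid | COc1c(C(=O)O)ccc2OC(C)(C)C=Cc12 | intermediate
13 | 6-iodo-5-methoxy-2,2-dimethyl-2H-chromene | COc1c(I)ccc2OC(C)(C)C=Cc12 | intermediate
14 | (5-methoxy-2,2-dimethyl-2H-chromen-6-yl)zinc iodide | COc1c([Zn]I)ccc2OC(C)(C)C=Cc12 | intermediate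
15 | (3R)-5,7-bis(tert-butyldimethylsilyloxy)-3-(5-methoxy-2,2-dimethyl-2H-chromen-6-yl)chroman-4-one | COc1c([C@@H]2COc3cc(O[Si](C)(C)C(C)(C)C)cc(O[Si](C)(C)C(C)(C)C)c3C2=O)ccc2c1C=CC(C)(C)O2 | intermediate
16 | (3R)-5,7-dihydroxy-3-(5-methoxy-2,2-dimethyl-2H-chromen-6-yl)chroman-4-one | COc1c([C@@H]2COc3cc(O)cc(O)c3C2=O)ccc2c1C=CC(C)(C)O2 | target

**Step count**
Total steps: 10. Longest linear sequence: 6 steps (steps 1–4, 9, 10 or steps 5–8, 9, 10).

**Steps most likely to fail**

Step 9 (Proposed new method). The catalyst may discriminate poorly between the faces of the ring-bound C3 radical, or the bromide may be diverted to the chromone (loss of HBr) or to the reduced chromanone before the C–C bond forms. The fallback sets out from 5 and 13 and returns at 15, using known chemistry throughout.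
- Palladium-catalysed enolate α-arylation of 5 with 13 (Pd2(dba)3, XPhos, K3PO4, toluene, 80 °C) should give racemic 5,7-bis(tert-butyldimethylsilyloxy)-3-(5-methoxy-2,2-dimethyl-2H-chromen-6-yl)chroman-4-one F1.
- Asymmetric transfer hydrogenation under dynamic kinetic resolution (RuCl(p-cymene)[(R,R)-TsDPEN], HCO2H/Et3N, EtOAc, rt) follows; C3 epimerises through the enol while one enantiomer is reduced. This should give (3R,4R)-cis-5,7-bis(tert-butyldimethylsilyloxy)-3-(5-methoxy-2,2-dimethyl-2H-chromen-6-yl)chroman-4-ol F2. The catalyst antipode is expected by analogy with aryl alkyl ketone reductions and is to be confirmed.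
- Dess–Martin oxidation (NaHCO3, CH2Cl2, 0 °C), which does not touch C3, returns to 15.

Step 8. Iodine may attack the chromene double bond or C8 instead of the ipso carbon, or decarboxylation may stall. The fallback sets out from 12 and returns at 13.
- Curtius rearrangement (DPPA, Et3N, toluene, 80 °C; then aqueous NaOH/THF) runs through 5-methoxy-2,2-dimethyl-2H-chromene-6-carbonyl azide F3 and 6-isocyanato-5-methoxy-2,2-dimethyl-2H-chromene F4 to 5-methoxy-2,2-dimethyl-2H-chromen-6-amine F5.
- Diazotisation–iodination (p-TsOH, NaNO2, KI, MeCN/H2O, 10 °C to rt) through 5-methoxy-2,2-dimethyl-2H-chromene-6-diazonium 4-methylbenzenesulfonate F6 then gives 13.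

Step 4. Electrophilic bromination of the trioxygenated benzene ring may compete, or the 5-O-silyl group may be lost to adventitious HBr. The fallback sets out from 5 and returns at 7, avoiding electrophilic bromine.
- Enol ether 6 is formed as in step 4 and subjected to Rubottom oxidation (mCPBA, NaHCO3, CH2Cl2, −20 °C), giving rac-5,7-bis(tert-butyldimethylsilyloxy)-3-(trimethylsilyloxy)chroman-4-one F7.
- Mild work-up (citric acid, MeOH) cleaves the trimethylsilyl ether to rac-3-hydroxy-5,7-bis(tert-butyldimethylsilyloxy)chroman-4-one F8.
- Appel bromination (PPh3, CBr4, CH2Cl2, 0 °C) then gives 7.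

**Further compounds**
F1 | step 9 | rac-5,7-bis(tert-butyldimethylsilyloxy)-3-(5-methoxy-2,2-dimethyl-2H-chromen-6-yl)chroman-4-one | COc1c(C2COc3cc(O[Si](C)(C)C(C)(C)C)cc(O[Si](C)(C)C(C)(C)C)c3C2=O)ccc2c1C=CC(C)(C)O2
F2 | step 9 | (3R,4R)-cis-5,7-bis(tert-butyldimethylsilyloxy)-3-(5-methoxy-2,2-dimethyl-2H-chromen-6-yl)chroman-4-ol | COc1c([C@@H]2COc3cc(O[Si](C)(C)C(C)(C)C)cc(O[Si](C)(C)C(C)(C)C)c3[C@@H]2O)ccc2c1C=CC(C)(C)O2
F3 | step 8 | 5-methoxy-2,2-dimethyl-2H-chromene-6-carbonyl azide | COc1c(C(=O)N=[N+]=[N-])ccc2OC(C)(C)C=Cc12
F4 | step 8 | 6-isocyanato-5-methoxy-2,2-dimethyl-2H-chromene | COc1c(N=C=O)ccc2OC(C)(C)C=Cc12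
F5 | step 8 | 5-methoxy-2,2-dimethyl-2H-chromen-6-amine | COc1c(N)ccc2OC(C)(C)C=Cc12
F6 | step 8 | 5-methoxy-2,2-dimethyl-2H-chromene-6-diazonium 4-methylbenzenesulfonate | COc1c([N+]#N)ccc2OC(C)(C)C=Cc12.Cc1ccc(S(=O)(=O)[O-])cc1
F7 | step 4 | rac-5,7-bis(tert-butyldimethylsilyloxy)-3-(trimethylsilyloxy)chroman-4-one | C[Si](C)(C)OC1COc2cc(O[Si](C)(C)C(C)(C)C)cc(O[Si](C)(C)C(C)(C)C)c2C1=O
F8 | step 4 | rac-3-hydroxy-5,7-bis(tert-butyldimethylsilyloxy)chroman-4-one | OC1COc2cc(O[Si](C)(C)C(C)(C)C)cc(O[Si](C)(C)C(C)(C)C)c2C1=O
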